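## Retrosynthetic overview

1. Ring A is the cyclohexenedione, ring B the cyclopentane, and rings C/D the pinane. The last operation saturates two isolated C=C bonds. Before that, ring B is closed by joining the spiro carbon of ring A to the isopropyl-bearing CH, through 5-exo radical attack of the 2-position of a 1,3-diketone on a prenyl-type alkene.
2. Ring A is not assembled as a six-membered ring. It grows from the four-membered ring of 3-methoxy-2,4,4-trimethylcyclobut-2-enone, which takes up the two carbons of a siloxyalkyne (the future spiro carbon and one C=O) in a 4π/[2+2]/4π/6π cascade.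
3. Enabling feature: the ring A segment C(=O)–CMe2–C(OMe)=C(Me) is, atom for atom, the dimethylketene/1-methoxypropyne cycloadduct. The 1,3,5-oxygen pattern is that of a cyclobutenone–oxyalkyne annulation. The quaternary CMe2 blocks aromatisation, and the spiro carbon between the two C=O groups is the nucleophilic alkyne carbon.
4. The siloxyalkyne comes from an α-quaternary aldehyde made from (+)-α-pinene via myrtenal. The quaternary pinane C2 is set by alkylation from the face opposite the CMe2 bridge.
5. Order of ring formation: C/D (chiral pool), four-membered ring, ring A, ring B.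

Key step: step 8

Assumption: the target SMILES is read as the (1R,5R)-(+)-α-pinene series. At pinane C2 the ring A spiro carbon lies on the side of the CMe2 bridge and the ring B CH2 on the side of the CH2 bridge.

## Route

Step 1
Reactants: 1 (1R,5R)-(+)-α-pinene
Product: 2 (1S,5R)-myrtenal
Conditions: SeO2 (1.1 equiv), 1,4-dioxane, 80 °C
Reagents that add atoms: selenium dioxide O=[Se]=O
Why: Riley allylic oxidation (ene reaction, [2,3]-shift, further oxidation) attacks the only allylic methyl group of the trisubstituted alkene and leaves both bridgehead stereocentres untouched.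

Step 2
Reactants: 2 (1S,5R)-myrtenal
Product: 3 N-cyclohexyl imine of myrtenal
Conditions: cyclohexylamine, MgSO4, Et2O, rt
Reagents that add atoms: cyclohexylamine NC1CCCCC1
Why: Imine condensation masks the aldehyde and makes the γ-hydrogens at C4 removable by an amide base.

Step 3
Reactants: 3 N-cyclohexyl imine of myrtenal; 4 5-bromo-2-methylpent-2-ene
Product: 7 (1S,2S,5S)-6,6-dimethyl-2-(4-methylpent-3-en-1-yl)bicyclo[3.1.1]hept-3-ene-2-carbaldehyde, via lithium azadienide 5 (not isolated), via alkylated imine 6 (not isolated)
Conditions: LiN(i-Pr)2, THF–DMPU, −78 to 0 °C; 4, −78 °C to rt; then AcOH–NaOAc–H2O, rt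
Reagents that add atoms: water O
Why: In this deconjugative α-alkylation of a lithiated α,β-unsaturated aldimine (metalloenamine alkylation), the halide should reach the planar C2 from the face opposite the CMe2 bridge, which sets the quaternary centre with the new chain anti and the formyl carbon syn to that bridge, and buffered hydrolysis then frees the aldehyde.

Step 4
Reactants: 7 the α-quaternary aldehyde
Product: 8 (1S,2S,5S)-2-ethynyl-6,6-dimethyl-2-(4-methylpent-3-en-1-yl)bicyclo[3.1.1]hept-3-ene
Conditions: dimethyl (1-diazo-2-oxopropyl)phosphonate, K2CO3, MeOH, rt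
Reagents that add atoms: Ohira–Bestmann reagent COP(=O)(OC)C(=[N+]=[N-])C(C)=O
Why: Seyferth–Gilbert homologation in the Ohira–Bestmann form turns the non-enolisable aldehyde into the terminal alkyne without touching the quaternary centre.

Step 5
Reactants: 8 the terminal alkyne
Product: 11 triisopropylsilyl ynol ether of 8, via lithium acetylide 9 (not isolated), via lithium ynolate 10 (not isolated)
Conditions: n-BuLi, THF, −78 °C; t-BuOOLi (from t-BuOOH and LiN(SiMe3)2), −78 to 0 °C; TIPSOTf, −78 °C
Reagents that add atoms: tert-butyl hydroperoxide CC(C)(C)OO; triisopropylsilyl triflate CC(C)[Si](OS(=O)(=O)C(F)(F)F)(C(C)C)C(C)C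
Why: Oxidation of a lithium acetylide by lithium tert-butyl peroxide gives the ynolate, which a bulky silyl triflate captures on oxygen (the standard siloxyalkyne synthesis).

Step 6
Reactants: 12 2-chloro-1,1-dimethoxyethane
Product: 14 1-methoxyprop-1-yne, via lithium methoxyacetylide 13 (not isolated)
Conditions: LiNEt2 (3.1 equiv), THF, 0 °C; MeI, DMPU, 0 °C to rt; distillation
Reagents that add atoms: iodomethane CI
Why: Base-induced loss of methanol and HCl from the chloroacetal, then deprotonation, gives the alkoxyacetylide, which is methylated on carbon (the classical alkynyl ether synthesis).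

Step 7
Reactants: 15 isobutyryl chloride; 14 1-methoxyprop-1-yne
Product: 17 3-methoxy-2,4,4-trimethylcyclobut-2-en-1-one, via dimethylketene 16 (not isolated)
Conditions: Et3N, Et2O, reflux
Reagents that add atoms: none
Why: Dehydrochlorination gives dimethylketene, and in the thermal ketene–ynol ether [2+2] cycloaddition the ketene carbonyl carbon bonds to the methyl-bearing, nucleophilic alkyne carbon, so only this regioisomer should form.

Step 8
Reactants: 11 triisopropylsilyl ynol ether; 17 3-methoxy-2,4,4-trimethylcyclobut-2-en-1-one
Product: 21 5-methoxy-4,6,6-trimethyl-2-[(1S,2S,5S)-6,6-dimethyl-2-(4-methylpent-3-en-1-yl)bicyclo[3.1.1]hept-3-en-2-yl]-3-(triisopropylsilyloxy)cyclohexa-2,4-dien-1-one, via vinylketene 18 (not isolated), via alkenylcyclobutenone 19 (not isolated), via dienylketene 20 (not isolated)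
Conditions: 17 (3 equiv, in portions), PhMe (0.5 M), 125 °C, sealed tube
Reagents that add atoms: none
Why: Proposed new method: heat opens the four-membered ring of 17 (conrotatory 4π cleavage of the C(=O)–CMe2 bond) to vinylketene 18, the oxygen-remote, nucleophilic alkyne carbon of 11 bonds to the ketene carbonyl carbon in a [2+2] cycloaddition to 19, a second 4π opening gives dienylketene 20, and its ketene carbon closes onto the CMe2 terminus, so that the four ring atoms of 17 reappear in a ring enlarged by the two alkyne carbons. The closest known reaction type is the Danheiser benzannulation of cyclobutenones with siloxyalkynes; beyond it lie the tert-alkyl group on the alkyne, the fully substituted vinylketene and the quaternary terminus, which rules out tautomerisation to a phenol and should stop the cascade at the cyclohexa-2,4-dienone. Ring A is the only ring closed, by a disrotatory 6π electrocyclisation of 20 that is fed from either double-bond isomer because both 4π openings are reversible. No lasting stereocentre is formed (the one in 19 is erased on opening), and the quaternary C2 of the pinene unit is carried through unchanged. The step needs regioselectivity, secured by the matched polarity of ketene carbon and siloxyalkyne, and chemoselectivity against a [1,5]-hydrogen shift in 18 and against ketene addition to the two isolated alkenes, for which 17 is used in excess and in portions and the intramolecular 6π closure of 20 should outrun any [2+2] reaction with the remote trisubstituted alkene.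

Step 9
Reactants: 21 the silyloxy cyclohexadienone
Product: 23 dispiro triene (24 with an isopropenyl group in place of isopropyl and a C3=C4 double bond in the pinane unit), via enol 22 (not isolated)
Conditions: Mn(OAc)3·2H2O (2.5 equiv), Cu(OAc)2·H2O (0.3 equiv), AcOH, 60 °C
Reagents that add atoms: none
Why: Solvolysis of the vinylogous silyl ester frees enol 22, Mn(OAc)3 oxidises it to the radical at the carbon between the two carbonyls (oxidative free-radical cyclisation with Mn(OAc)3/Cu(OAc)2), 5-exo-trig attack on the CH end of the trisubstituted alkene closes ring B through a chair-like transition state in which the bulkier bridgehead C1 of the pinene unit is pseudo-equatorial and the developing Me2C radical turns away from it and from the CMe2-flanked carbonyl of ring A, which should set the spiro carbon (R) and the neighbouring CH (R), and Cu(OAc)2 turns the tertiary radical into the isopropenyl group.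

Step 10
Reactants: 23 dispiro triene
Product: 24 target CNP0307059.1
Conditions: H2 (1 atm), Pd on carbon (Pd/C), EtOAc, rt
Reagents that add atoms: none
Why: Heterogeneous hydrogenation saturates the 1,1-disubstituted and the cis-disubstituted alkene without creating a stereocentre, while the tetrasubstituted vinylogous ester C=C and the hindered ketones of ring A should stay untouched.

## Compound list

1 | (1R,5R)-(+)-α-pinene | CC1=CC[C@@H]2C[C@H]1C2(C)C | starting material
2 | (1S,5R)-myrtenal, (1S,5R)-6,6-dimethylbicyclo[3.1.1]hept-2-ene-2-carbaldehyde | O=CC1=CC[C@@H]2C[C@H]1C2(C)C | intermediate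
3 | (E)-N-cyclohexyl imine of (1S,5R)-myrtenal | C1CCCCC1/N=C/C1=CC[C@@H]2C[C@H]1C2(C)C | intermediate
4 | 5-bromo-2-methylpent-2-ene | CC(C)=CCCBr | starting material
5 | lithium azadienide of 3 (deprotonated at C4) | [Li+].[N-](C1CCCCC1)C=C1C=C[C@@H]2C[C@H]1C2(C)C | intermediate
6 | N-cyclohexyl imine of 7 | C1CCCCC1N=C[C@@]1(CCC=C(C)C)C=C[C@@H]2C[C@H]1C2(C)C | intermediate
7 | (1S,2S,5S)-6,6-dimethyl-2-(4-methylpent-3-en-1-yl)bicyclo[3.1.1]hept-3-ene-2-carbaldehyde (chain anti, CHO syn to the CMe2 bridge) | O=C[C@@]1(CCC=C(C)C)C=C[C@@H]2C[C@H]1C2(C)C | intermediate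
8 | (1S,2S,5S)-2-ethynyl-6,6-dimethyl-2-(4-methylpent-3-en-1-yl)bicyclo[3.1.1]hept-3-ene | C#C[C@@]1(CCC=C(C)C)C=C[C@@H]2C[C@H]1C2(C)C | intermediate
9 | lithium acetylide of 8 | [Li+].[C-]#C[C@@]1(CCC=C(C)C)C=C[C@@H]2C[C@H]1C2(C)C | intermediate
10 | lithium ynolate derived from 8 | [Li+].[O-]C#C[C@@]1(CCC=C(C)C)C=C[C@@H]2C[C@H]1C2(C)C | intermediate
11 | triisopropylsilyl ynol ether, {[(1S,2S,5S)-6,6-dimethyl-2-(4-methylpent-3-en-1-yl)bicyclo[3.1.1]hept-3-en-2-yl]ethynyloxy}triisopropylsilane | CC(C)[Si](OC#C[C@@]1(CCC=C(C)C)C=C[C@@H]2C[C@H]1C2(C)C)(C(C)C)C(C)C | intermediate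
12 | 2-chloro-1,1-dimethoxyethane | COC(CCl)OC | starting material
13 | lithium methoxyacetylide | [Li+].[C-]#COC | intermediate
14 | 1-methoxyprop-1-yne | CC#COC | intermediate
15 | isobutyryl chloride | CC(C)C(=O)Cl | starting material
16 | dimethylketene | CC(C)=C=O | intermediate
17 | 3-methoxy-2,4,4-trimethylcyclobut-2-en-1-one | COC1=C(C)C(=O)C1(C)C | intermediate
18 | vinylketene, 3-methoxy-2,4-dimethylpenta-1,3-dien-1-one | COC(=C(C)C)C(C)=C=O | intermediate
19 | 4-(1-methoxy-2-methylprop-1-enyl)-4-methyl-2-(pinenyl)-3-(triisopropylsilyloxy)cyclobut-2-en-1-one (both epimers at C4 of the four-membered ring) | COC(=C(C)C)C1(C)C(=O)C([C@@]3(CCC=C(C)C)C=C[C@@H]2C[C@H]3C2(C)C)=C1O[Si](C(C)C)(C(C)C)C(C)C | intermediate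
20 | dienylketene (ketene-bearing carbon and methoxyalkenyl group cis on the central C=C) | O=C=C([C@@]3(CCC=C(C)C)C=C[C@@H]2C[C@H]3C2(C)C)/C(O[Si](C(C)C)(C(C)C)C(C)C)=C(C)\C(OC)=C(C)C | intermediate
21 | 5-methoxy-4,6,6-trimethyl-2-[(1S,2S,5S)-6,6-dimethyl-2-(4-methylpent-3-en-1-yl)bicyclo[3.1.1]hept-3-en-2-yl]-3-(triisopropylsilyloxy)cyclohexa-2,4-dien-1-one | COC1=C(C)C(O[Si](C(C)C)(C(C)C)C(C)C)=C(C(=O)C1(C)C)[C@@]3(CCC=C(C)C)C=C[C@@H]2C[C@H]3C2(C)C | intermediate
22 | 3-hydroxy-5-methoxy-4,6,6-trimethyl-2-(same pinenyl group)cyclohexa-2,4-dien-1-one (enol of the 1,3-diketone) | COC1=C(C)C(O)=C(C(=O)C1(C)C)[C@@]3(CCC=C(C)C)C=C[C@@H]2C[C@H]3C2(C)C | intermediate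
23 | dispiro triene: ring A as in 24, spiro carbon R, ring B CH (R) bearing isopropenyl, pinene unit with C3=C4 | COC1=C(C)C(=O)[C@@]2(C(=O)C1(C)C)[C@@H](C(C)=C)CC[C@@]21C=C[C@@H]2C[C@H]1C2(C)C | intermediate
24 | CNP0307059.1: 5-methoxy-4,6,6-trimethylcyclohex-4-ene-1,3-dione spiro-linked at C2 (R) to a cyclopentane. One neighbour of the spiro carbon in ring B is the CH (R) bearing isopropyl, cis to the carbonyl next to C(Me)=. The other neighbour is C2 (R) of a (1S,5R)-6,6-dimethylbicyclo[3.1.1]heptane, with the ring A carbon syn to the CMe2 bridge | COC1=C(C)C(=O)[C@@]2(C(=O)C1(C)C)[C@@H](C(C)C)CC[C@@]21CC[C@@H]2C[C@H]1C2(C)C | target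

## Step count and main risks

Total step count: 10. Longest linear sequence: 8 (steps 1–5 and 8–10).

**Step 8.**
- **What may go wrong:** the vinylketene may drain away through a [1,5]-hydrogen shift from its Z-methyl group, or the tert-alkyl group may block the [2+2] addition.
- **Fallback:** this fallback enlarges a five-membered 1,2-diketone by one atom instead. It sets out from 7 and comes back at 22. Hydrazine hydrate in EtOH would give the hydrazone F1, and MnO2 in Et2O at 0 °C the diazoalkane F2. In parallel, Claisen condensation of 2-methylpentan-3-one with dimethyl oxalate (NaOMe, MeOH) would give 3,3,5-trimethylcyclopentane-1,2,4-trione F3. O-Methylation with TMSCHN2, followed by separation of the enol ether isomers, would give 4-methoxy-3,5,5-trimethylcyclopent-3-ene-1,2-dione F4. Slow addition of F2 to F4 (Et2O, −78 to 0 °C) is a Büchner–Curtius–Schlotterbeck ring enlargement. The diazo carbon adds to the non-conjugated carbonyl, the neighbouring acyl group migrates as dinitrogen leaves, and the inserted carbon ends between both carbonyls. The product is 22, which would be taken on under the conditions of step 9.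

**Step 9.**
- **What may go wrong:** oxidation of the crowded enol may be slow, the facial selectivity of the radical closure may be poor, or a ring A carbonyl oxygen may capture the tertiary cation.
- **Fallback:** this fallback closes the same bond as a polar, ligand-controlled reaction. It sets out from 21 and comes back at 23. Allylic oxidation of the E-methyl group (catalytic SeO2, t-BuOOH, CH2Cl2) would give the allylic alcohol F5. Methyl chloroformate and pyridine would convert it into the allylic methyl carbonate F6. Zerovalent palladium (Pd2(dba)3·CHCl3 with a chiral DACH-phenyl Trost diphosphine, CH2Cl2) would ionise F6. The liberated methoxide would unmask the silyl enol ether, and 5-exo Tsuji–Trost attack of the diketone carbon on the inner allyl terminus would give 23. The choice of ligand enantiomer is then available to reinforce the substrate bias.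

**Step 3.**
- **What may go wrong:** the basic azadienide may cause E2 elimination of the homoallylic bromide, or attack may occur at the γ-position.
- **Fallback:** this fallback builds the side chain in two stages. It sets out from 5 and comes back at 7. Alkylation with 2-(2-bromoethyl)-1,3-dioxolane would give the dioxolane imine F7. Aqueous HCl in THF would unmask both functions to the dialdehyde F8. One equivalent of isopropylidenetriphenylphosphorane (from isopropyltriphenylphosphonium iodide and n-BuLi, THF, −78 °C) should undergo the Wittig reaction only at the unhindered chain aldehyde, which gives 7.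

## Further compounds

F1 | step 8 | hydrazone of 7 | NN=C[C@@]1(CCC=C(C)C)C=C[C@@H]2C[C@H]1C2(C)C
F2 | step 8 | (1S,2S,5S)-2-(diazomethyl)-6,6-dimethyl-2-(4-methylpent-3-en-1-yl)bicyclo[3.1.1]hept-3-ene | [N-]=[N+]=C[C@@]1(CCC=C(C)C)C=C[C@@H]2C[C@H]1C2(C)C
F3 | step 8 | 3,3,5-trimethylcyclopentane-1,2,4-trione | CC1C(=O)C(=O)C(C)(C)C1=O
F4 | step 8 | 4-methoxy-3,5,5-trimethylcyclopent-3-ene-1,2-dione | COC1=C(C)C(=O)C(=O)C1(C)C
F5 | step 9 | (E)-allylic alcohol of 21 | COC1=C(C)C(O[Si](C(C)C)(C(C)C)C(C)C)=C(C(=O)C1(C)C)[C@@]3(CC/C=C(\C)CO)C=C[C@@H]2C[C@H]3C2(C)C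
F6 | step 9 | (E)-allylic methyl carbonate of F5 | COC1=C(C)C(O[Si](C(C)C)(C(C)C)C(C)C)=C(C(=O)C1(C)C)[C@@]3(CC/C=C(\C)COC(=O)OC)C=C[C@@H]2C[C@H]3C2(C)C
F7 | step 3 | N-cyclohexyl imine of 2-[2-(1,3-dioxolan-2-yl)ethyl]-6,6-dimethylbicyclo[3.1.1]hept-3-ene-2-carbaldehyde | C1CCCCC1N=C[C@@]1(CCC2OCCO2)C=C[C@@H]2C[C@H]1C2(C)C
F8 | step 3 | 6,6-dimethyl-2-(3-oxopropyl)bicyclo[3.1.1]hept-3-ene-2-carbaldehyde | O=C[C@@]1(CCC=O)C=C[C@@H]2C[C@H]1C2(C)C
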